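Everything hangs on seeing the pyranone ring of the chromanone as a masked vicinal tricarbonyl: its ketal carbon C2, the hydroxylated C3 that carries flavan C8, and the C4 ketone all sit at carbonyl oxidation level. Cutting the C3–C8 bond and both C2–O bonds therefore leads back to an unsymmetrical diaryl 1,2,3-trione and a flavan with a single free ring A phenol. One squaramide-catalysed operation forges C8–C3 at the middle carbonyl, sets the C3 carbinol and lets O7 close the dihydrofuran as a hemiketal; debenzylation and acid later drain all hemiketal forms into the cis-fused ketal. The immediate precursors are a tetrabenzylated trione and (2S)-7,4'-dihydroxy-5-silyloxyflavan, whose bulky silyl ether shields C6.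

Key step: step 13

Numbering: flavonoid locants are used; C2, C3 and C4 without further label belong to the chromanone unit, and "flavan C…/O…" to the flavan unit.

Remark on the chemistry: the sense of induction of the pyridine-oxazoline ligand (step 9) and of the squaramide (step 13) is assumed by analogy and would be checked on the first run; the ligand antipode or the pseudoenantiomeric (quinine-derived) catalyst would be used if the opposite sense is found.

Step 1
Reactants: 1 2,4,6-trihydroxyacetophenone
Product: 2 2,4,6-tris(benzyloxy)acetophenone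
Conditions: BnBr (3.6 equiv), K2CO3 (4.5 equiv), DMF, 70 °C
Reagents that add atoms: benzyl bromide, BrCc1ccccc1
Why: Williamson ether synthesis in which excess bromide and warm DMF also alkylate the two chelated ortho hydroxyls, the acyl group damping C-benzylation of the phloroglucinol ring.

Step 2
Reactants: 2 2,4,6-tris(benzyloxy)acetophenone; 3 methyl 4-(benzyloxy)benzoate
Product: 4 1-[4-(benzyloxy)phenyl]-3-[2,4,6-tris(benzyloxy)phenyl]propane-1,3-dione
Conditions: NaH (3 equiv), THF, reflux; then 1 M HCl
Reagents that add atoms: none
Why: Crossed Claisen condensation in which the methyl ketone is the only enolisable partner (the ester has no α-hydrogen and the hindered ketone does not self-condense) and deprotonation of the 1,3-diketone product drives the equilibrium.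

Step 3
Reactants: 4 1-[4-(benzyloxy)phenyl]-3-[2,4,6-tris(benzyloxy)phenyl]propane-1,3-dione
Product: 5 2-diazo-1-[4-(benzyloxy)phenyl]-3-[2,4,6-tris(benzyloxy)phenyl]propane-1,3-dione
Conditions: 4-acetamidobenzenesulfonyl azide (1.2 equiv), Et3N, MeCN, 0 °C to rt
Reagents that add atoms: 4-acetamidobenzenesulfonyl azide, CC(=O)Nc1ccc(cc1)S(=O)(=O)N=[N+]=[N-]
Why: Regitz diazo transfer to the acidic central methylene of a 1,3-diketone, which needs only an amine base and leaves the benzyl ethers untouched.

Step 4
Reactants: 5 2-diazo-1-[4-(benzyloxy)phenyl]-3-[2,4,6-tris(benzyloxy)phenyl]propane-1,3-dione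
Product: 6 1-[4-(benzyloxy)phenyl]-3-[2,4,6-tris(benzyloxy)phenyl]propane-1,2,3-trione
Conditions: dimethyldioxirane (acetone solution, 1.5 equiv), CH2Cl2, 0 °C to rt; evaporate, toluene azeotrope, store over 4 Å MS
Reagents that add atoms: dimethyldioxirane, CC1(C)OO1
Why: Oxygen-atom transfer from the dioxirane to the diazo carbon with loss of N2 should give the vicinal tricarbonyl under neutral, anhydrous conditions with only volatile by-products, so the moisture-sensitive trione needs no chromatography.

Step 5
Reactants: 1 2,4,6-trihydroxyacetophenone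
Product: 7 4,6-bis(benzyloxy)-2-hydroxyacetophenone
Conditions: BnBr (2.1 equiv), K2CO3 (2.2 equiv), acetone, reflux
Reagents that add atoms: benzyl bromide, BrCc1ccccc1
Why: Williamson ether synthesis that should stop at the bis-ether because the last hydroxyl is hydrogen-bonded to the ketone and far less nucleophilic.

Step 6
Reactants: 7 4,6-bis(benzyloxy)-2-hydroxyacetophenone
Product: 9 5,7-bis(benzyloxy)chromone, via enaminone 8 (not isolated)
Conditions: Me2NCH(OMe)2 (3 equiv), toluene, 95 °C; evaporate; conc. aq HCl, CH2Cl2, 40 °C
Reagents that add atoms: N,N-dimethylformamide dimethyl acetal, COC(OC)N(C)C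
Why: Condensation of the methyl ketone with the amide acetal gives the enaminone, and acid then promotes 6-endo addition of the phenol and loss of dimethylamine (standard enaminone chromone synthesis).

Step 7
Reactants: 9 5,7-bis(benzyloxy)chromone
Product: 10 7-(benzyloxy)-5-hydroxychromone
Conditions: BCl3 (1.1 equiv), CH2Cl2, −78 °C; water quench
Reagents that add atoms: none
Why: Chelation-controlled Lewis-acid dealkylation in which BCl3 bound to the chromone C4 carbonyl cleaves only the peri 5-benzyl ether, so O5 and O7 become differentiated.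

Step 8
Reactants: 10 7-(benzyloxy)-5-hydroxychromone
Product: 11 7-(benzyloxy)-5-(triisopropylsilyloxy)chromone
Conditions: TIPSOTf (1.3 equiv), Et3N, CH2Cl2, 0 °C to rt
Reagents that add atoms: triisopropylsilyl trifluoromethanesulfonate, CC(C)[Si](C(C)C)(C(C)C)OS(=O)(=O)C(F)(F)F
Why: O-Silylation with the reactive silyl triflate overcomes the hydrogen bond of the chelated phenol and installs the bulky group that later shields flavan C6.

Step 9
Reactants: 11 7-(benzyloxy)-5-(triisopropylsilyloxy)chromone; 12 4-(benzyloxy)phenylboronic acid
Product: 13 (2S)-7,4'-bis(benzyloxy)-5-(triisopropylsilyloxy)flavanone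
Conditions: 12 (2 equiv), Pd(OCOCF3)2 (divalent palladium, 10 mol %), (R)-4-tert-butyl-2-(pyridin-2-yl)-4,5-dihydrooxazole (12 mol %), NH4PF6 (30 mol %), H2O (5 equiv), ClCH2CH2Cl, 60 °C
Reagents that add atoms: none
Why: Enantioselective palladium-catalysed conjugate addition of an arylboronic acid to a chromone (transmetalation, enone insertion, protonation of the palladium enolate), in which the pyridine-oxazoline ligand sets flavan C2 as S and the base-free medium avoids retro-oxa-Michael racemisation.

Step 10
Reactants: 13 (2S)-7,4'-bis(benzyloxy)-5-(triisopropylsilyloxy)flavanone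
Product: 14 (2S)-7,4'-bis(benzyloxy)-5-(triisopropylsilyloxy)flavan-4-ol (both flavan C4 epimers; mainly 2,4-cis expected)
Conditions: NaBH4, CeCl3·7H2O, MeOH/THF, −40 to 0 °C
Reagents that add atoms: none
Why: Luche-type borohydride reduction of the aryl ketone in a buffered protic medium, which keeps the peri silyl ether from migrating to the new alkoxide; the flavan C4 configuration is irrelevant because the centre is removed next.

Step 11
Reactants: 14 (2S)-7,4'-bis(benzyloxy)-5-(triisopropylsilyloxy)flavan-4-ol
Product: 15 (2S)-7,4'-bis(benzyloxy)-5-(triisopropylsilyloxy)flavan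
Conditions: Et3SiH (4 equiv), CF3CO2H (2.5 equiv), CH2Cl2, −40 °C; Et3N quench
Reagents that add atoms: none
Why: Ionic hydrogenation in which the 4-ol ionises already at low temperature to a benzylic cation stabilised by three ortho/para oxygens and is trapped by the silane, while the cold, brief acid exposure should leave the flavan C2–O1 benzylic ether and hence the flavan C2 stereocentre intact.

Step 12
Reactants: 15 (2S)-7,4'-bis(benzyloxy)-5-(triisopropylsilyloxy)flavan
Product: 16 (2S)-7,4'-dihydroxy-5-(triisopropylsilyloxy)flavan
Conditions: H2 (1 atm), Pd/C (10 %), EtOAc/THF, rt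
Reagents that add atoms: none
Why: Catalytic hydrogenolysis of the two aryl benzyl ethers under neutral conditions, which is expected to spare the cyclic flavan C2–O1 ether and the aryl silyl ether as in debenzylations of catechin-type flavans.

Step 13
Reactants: 6 1-[4-(benzyloxy)phenyl]-3-[2,4,6-tris(benzyloxy)phenyl]propane-1,2,3-trione; 16 (2S)-7,4'-dihydroxy-5-(triisopropylsilyloxy)flavan
Product: 18 furo-fused flavan hemiketal (C3 carbinol R; hemiketal carbon S as drawn; flavan C2 S), via open-chain carbinol 17 (not isolated)
Conditions: N-[3,5-bis(trifluoromethyl)phenyl]-N'-(9-deoxy-epi-quinidin-9-yl)squaramide (10 mol %), 4 Å MS, toluene/CH2Cl2, −20 °C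
Reagents that add atoms: none
Why: Proposed new method: the quinuclidine nitrogen hydrogen-bonds the 7-OH of 16 while the two squaramide N–H bonds clamp the central and one flanking carbonyl of 6, so that flavan C8 adds to the central, most electrophilic carbonyl and tautomerisation of the cyclohexadienone restores the arene to leave carbinol 17. The closest known reactions are the ninhydrin–phenol condensation that gives cis-fused hydroxy-indenobenzofuranones and squaramide-catalysed ortho Friedel–Crafts hydroxyalkylations of naphthols and electron-rich phenols with isatins or trifluoropyruvates; an acyclic, unsymmetrical diaryl trione has not been used as the electrophile in an enantioselective version. The dihydrofuran ring then closes by reversible 5-exo-trig addition of O7 to the planar 4-benzyloxybenzoyl carbonyl, the alternative hemiketal on the twisted, di-ortho-substituted aroyl carbonyl being reversible and less favoured. The C3 carbinol centre is set by the catalyst, which must distinguish the two faces of the central carbonyl through the steric contrast between its flat and its twisted aroyl neighbour (flavan C2 is too remote to assist), whereas the hemiketal carbon is under thermodynamic control and need not be controlled because both epimers converge in step 14. The step needs C8 rather than C6 attack, secured by the bulky 5-O-triisopropylsilyl group next to C6 and by the 7-OH that directs ortho attack, and it needs the ring B phenol to stay a spectator, which its far lower ring nucleophilicity should ensure.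

Step 14
Reactants: 18 furo-fused flavan hemiketal
Product: 20 5-O-triisopropylsilyl ether of the target ketal, via debenzylated hemiketal 19 (not isolated)
Conditions: H2 (1 atm), Pd/C (10 %), THF, rt; filter; camphorsulfonic acid (0.2 equiv), 4 Å MS, THF, rt to 40 °C
Reagents that add atoms: none
Why: Neutral hydrogenolysis frees the four phenols and acid then ionises the hemiketal to an aryl-stabilised oxocarbenium ion that the ring A ortho-hydroxyl traps in a 6-exo closure; only a cis-fused 5/6 ketal can form, so the C2 ketal configuration (R) is relayed from C3 and all hemiketal and ring-chain forms converge on one product.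

Step 15
Reactants: 20 5-O-triisopropylsilyl ether of the target ketal
Product: 21 CNP0208300.2 (target)
Conditions: HF·pyridine, pyridine, THF, 0 °C to rt
Reagents that add atoms: none
Why: Fluoride-mediated cleavage of the aryl silyl ether under mildly acidic conditions, chosen to avoid base-induced α-ketol rearrangement or opening of the polyphenolic ketal.

Compound list
1 | 2,4,6-trihydroxyacetophenone | CC(=O)c1c(O)cc(O)cc1O | starting material
2 | 2,4,6-tris(benzyloxy)acetophenone | CC(=O)c1c(OCc2ccccc2)cc(OCc2ccccc2)cc1OCc1ccccc1 | intermediate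
3 | methyl 4-(benzyloxy)benzoate | COC(=O)c1ccc(OCc2ccccc2)cc1 | starting material
4 | 1-[4-(benzyloxy)phenyl]-3-[2,4,6-tris(benzyloxy)phenyl]propane-1,3-dione | O=C(CC(=O)c1c(OCc2ccccc2)cc(OCc2ccccc2)cc1OCc1ccccc1)c1ccc(OCc2ccccc2)cc1 | intermediate
5 | 2-diazo-1-[4-(benzyloxy)phenyl]-3-[2,4,6-tris(benzyloxy)phenyl]propane-1,3-dione | O=C(C(=[N+]=[N-])C(=O)c1c(OCc2ccccc2)cc(OCc2ccccc2)cc1OCc1ccccc1)c1ccc(OCc2ccccc2)cc1 | intermediate
6 | 1-[4-(benzyloxy)phenyl]-3-[2,4,6-tris(benzyloxy)phenyl]propane-1,2,3-trione | O=C(C(=O)C(=O)c1c(OCc2ccccc2)cc(OCc2ccccc2)cc1OCc1ccccc1)c1ccc(OCc2ccccc2)cc1 | intermediate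
7 | 4,6-bis(benzyloxy)-2-hydroxyacetophenone | CC(=O)c1c(O)cc(OCc2ccccc2)cc1OCc1ccccc1 | intermediate
8 | (E)-1-[4,6-bis(benzyloxy)-2-hydroxyphenyl]-3-(dimethylamino)prop-2-en-1-one | CN(C)/C=C/C(=O)c1c(O)cc(OCc2ccccc2)cc1OCc1ccccc1 | intermediate
9 | 5,7-bis(benzyloxy)chromone | O=c1ccoc2cc(OCc3ccccc3)cc(OCc3ccccc3)c12 | intermediate
10 | 7-(benzyloxy)-5-hydroxychromone | O=c1ccoc2cc(OCc3ccccc3)cc(O)c12 | intermediate
11 | 7-(benzyloxy)-5-(triisopropylsilyloxy)chromone | O=c1ccoc2cc(OCc3ccccc3)cc(O[Si](C(C)C)(C(C)C)C(C)C)c12 | intermediate
12 | 4-(benzyloxy)phenylboronic acid | OB(O)c1ccc(OCc2ccccc2)cc1 | starting material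
13 | (2S)-7,4'-bis(benzyloxy)-5-(triisopropylsilyloxy)flavanone | c1ccccc1COc1cc(O[Si](C(C)C)(C(C)C)C(C)C)c2c(c1)O[C@H](c1ccc(OCc3ccccc3)cc1)CC2=O | intermediate
14 | (2S)-7,4'-bis(benzyloxy)-5-(triisopropylsilyloxy)flavan-4-ol, both C4 epimers | c1ccccc1COc1cc(O[Si](C(C)C)(C(C)C)C(C)C)c2c(c1)O[C@H](c1ccc(OCc3ccccc3)cc1)CC2O | intermediate
15 | (2S)-7,4'-bis(benzyloxy)-5-(triisopropylsilyloxy)flavan | c1ccccc1COc1cc(O[Si](C(C)C)(C(C)C)C(C)C)c2c(c1)O[C@H](c1ccc(OCc3ccccc3)cc1)CC2 | intermediate
16 | (2S)-7,4'-dihydroxy-5-(triisopropylsilyloxy)flavan | Oc1cc(O[Si](C(C)C)(C(C)C)C(C)C)c2c(c1)O[C@H](c1ccc(O)cc1)CC2 | intermediate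
17 | (2S)-2-hydroxy-1-[4-(benzyloxy)phenyl]-2-[(2S)-7-hydroxy-2-(4-hydroxyphenyl)-5-(triisopropylsilyloxy)chroman-8-yl]-3-[2,4,6-tris(benzyloxy)phenyl]propane-1,3-dione (open-chain carbinol) | Oc3cc(O[Si](C(C)C)(C(C)C)C(C)C)c4c(c3[C@](O)(C(=O)c5ccc(OCc6ccccc6)cc5)C(=O)c5c(OCc6ccccc6)cc(OCc6ccccc6)cc5OCc5ccccc5)O[C@H](c1ccc(O)cc1)CC4 | intermediate
18 | hemiketal: (2S)-flavan whose O7 and C8 are bridged into a dihydrofuran by C(OH)(4-benzyloxyphenyl) on O7 and C(OH)[2,4,6-tris(benzyloxy)benzoyl] on C8; carbinol carbon R, hemiketal carbon S as drawn (epimers equilibrate); 4'-OH free, 5-O-triisopropylsilyl | O[C@@]2(c3ccc(OCc4ccccc4)cc3)Oc3cc(O[Si](C(C)C)(C(C)C)C(C)C)c4c(c3[C@@]2(O)C(=O)c2c(OCc5ccccc5)cc(OCc5ccccc5)cc2OCc2ccccc2)O[C@H](c1ccc(O)cc1)CC4 | intermediate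
19 | debenzylated hemiketal: as 18 with 4-hydroxyphenyl and 2,4,6-trihydroxybenzoyl groups (same configurations, ring-chain tautomers equilibrate) | O[C@@]2(c3ccc(O)cc3)Oc3cc(O[Si](C(C)C)(C(C)C)C(C)C)c4c(c3[C@@]2(O)C(=O)c2c(O)cc(O)cc2O)O[C@H](c1ccc(O)cc1)CC4 | intermediate
20 | 5-O-triisopropylsilyl ether (flavan O5) of the target; chromanone C2 R, C3 R, flavan C2 S, cis-fused ketal | O=C1c2c(O)cc(O)cc2O[C@@]2(c3ccc(O)cc3)Oc3cc(O[Si](C(C)C)(C(C)C)C(C)C)c4c(c3[C@@]12O)O[C@H](c1ccc(O)cc1)CC4 | intermediate
21 | CNP0208300.2: (2R,3R)-3,5,7-trihydroxy-2-(4-hydroxyphenyl)chroman-4-one whose C2 and C3 are joined to O7 and C8 of (2S)-5,7,4'-trihydroxyflavan in a cis-fused dihydrofuran ketal | O=C1c2c(O)cc(O)cc2O[C@@]2(c3ccc(O)cc3)Oc3cc(O)c4c(c3[C@@]12O)O[C@H](c1ccc(O)cc1)CC4 | target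

Total step count: 15. Longest linear sequence: 11 steps (steps 5 to 15, from compound 1); the trione branch (steps 1 to 4) joins at step 13.

The three steps most likely to fail

First, step 13, the step that rests on a proposed new method. What may go wrong is weak catalyst control over the face of the central carbonyl, because the uncatalysed addition of the very nucleophilic phenol to the highly electrophilic trione can compete and deliver both C3 configurations. The fallback for step 13 uses known chemistry and sets out from 6 and 16. The two are condensed without a chiral catalyst in acetic acid at room temperature, the acid-promoted Friedel–Crafts hydroxyalkylation and hemiketalisation known from ninhydrin–phenol condensations. Since flavan C2 is already fixed as S, this should give two diastereomers, 18 and its C3-epimeric hemiketal F1 in which the carbinol carbon is S. The pair should be separable by chromatography. The fallback comes back to the route at 18, at the cost of the material that ends up as the epimer F1 .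

Second, step 9. What may go wrong is sluggish insertion into the electron-rich, peri-silyloxy chromone, with protodeboronation of 12, partial loss of the silyl group or eroded enantioselectivity. The fallback for step 9 sets out from 11 and moves the stereochemical decision from the C–C bond formation to a resolution. Copper-catalysed conjugate addition of 4-(benzyloxy)phenylmagnesium bromide to 11 (CuBr·SMe2, Me3SiCl, THF, −78 °C, acidic work-up) should give racemic 7,4'-bis(benzyloxy)-5-(triisopropylsilyloxy)flavanone F2 in one operation. The racemic flavanone F2 is then submitted to asymmetric transfer hydrogenation in HCO2H/Et3N, run as a kinetic resolution. The catalyst is RuCl(p-cymene)[(S,S)-TsDPEN] or its (R,R) antipode, whichever is matched to the (2S)-ketone; both are complexes of divalent ruthenium. This should reduce only the (2S)-enantiomer, to the 2,4-cis flavan-4-ol, while the slower enantiomer stays behind as ketone and is removed by chromatography. The fallback comes back to the route at 14, obtained here as its 2,4-cis epimer.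

Third, step 14. What may go wrong is reduction of the ring-opened aryl ketone tautomer or hydrogenolytic loss of a benzylic C–O bond of the hemiketal while the four benzyl ethers are cleaved. The fallback for step 14 sets out from 18 and locks the hemiketal before any hydrogen is admitted. Treatment of 18 with camphorsulfonic acid in MeOH/HC(OMe)3 should give the mixed methyl ketal F3 which can no longer open to a ketone. Hydrogenolysis of the methyl ketal F3 over Pd/C in THF should then give the debenzylated methyl ketal F4 with its four free phenols. Catalytic camphorsulfonic acid in THF should convert the debenzylated methyl ketal F4 by intramolecular transketalisation, the ring A ortho-hydroxyl displacing methanol. The fallback comes back to the route at 20.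

Further compounds
F1 | step 13 | C3 epimer of 18: carbinol carbon S, hemiketal carbon R as drawn, flavan C2 S | O[C@]2(c3ccc(OCc4ccccc4)cc3)Oc3cc(O[Si](C(C)C)(C(C)C)C(C)C)c4c(c3[C@]2(O)C(=O)c2c(OCc5ccccc5)cc(OCc5ccccc5)cc2OCc2ccccc2)O[C@H](c1ccc(O)cc1)CC4
F2 | step 9 | racemic 7,4'-bis(benzyloxy)-5-(triisopropylsilyloxy)flavanone | O=C1CC(c2ccc(OCc3ccccc3)cc2)Oc2cc(OCc3ccccc3)cc(O[Si](C(C)C)(C(C)C)C(C)C)c12
F3 | step 14 | mixed methyl ketal of 18 (hemiketal OH replaced by OMe; one ketal epimer drawn) | CO[C@@]2(c3ccc(OCc4ccccc4)cc3)Oc3cc(O[Si](C(C)C)(C(C)C)C(C)C)c4c(c3[C@@]2(O)C(=O)c2c(OCc5ccccc5)cc(OCc5ccccc5)cc2OCc2ccccc2)O[C@H](c1ccc(O)cc1)CC4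
F4 | step 14 | debenzylated methyl ketal (F3 with four free phenols in place of the benzyl ethers) | CO[C@@]2(c3ccc(O)cc3)Oc3cc(O[Si](C(C)C)(C(C)C)C(C)C)c4c(c3[C@@]2(O)C(=O)c2c(O)cc(O)cc2O)O[C@H](c1ccc(O)cc1)CC4
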